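**Plan**
Retrosynthesis: three late adjustments of ring B (C4–H/C5–H, C5–OMe, C7=C7a) lead back to the cis-fused enone 18; cutting O1–C7a then opens ring A to the cyclohexa-2,5-dienone 17.
Enabling feature: C3a carries allyl, C3 and two ring arms (C4=C5 and C7=C7a) that are identical in 17, so closing O1–C7a of ring A on one arm defines the quaternary centre.
Ring B of 17 is cut by a Robinson disconnection (Michael bond C3a–CH2, aldol C=C) and at the C3a–allyl bond; the remaining chain is cut at C2–C3 (crotylboration of the aryl aldehyde).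
Forward order: C2–C3 chain, two-carbon extension, allylation at the future C3a, ring B (annulation, dehydrogenation), ring A (oxa-Michael), then the oxidation pattern of ring B.
Stereochemistry: C2 and C3 from a catalyst-controlled (Z)-crotylboration; C3a (and transient C7a) from arm selection in the reversible oxa-Michael closure; C5 from kinetic protonation anti to allyl.

Key step: step 9

Remark: 9, 10, 13, 14 and 15 are epimer mixtures at the carbon that becomes C3a (12 is an E/Z mixture), which is harmless because that carbon is prochiral in 16 and 17; the oxirane of 21 is drawn anti to allyl, but either face serves.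

**Step 1**
Reactants: 1 3,4,5-trimethoxybenzaldehyde; 2 (Z)-crotylboronic acid pinacol ester
Product: 3 (1R,2S)-2-methyl-1-(3,4,5-trimethoxyphenyl)but-3-en-1-ol
Conditions: (R)-3,3'-bis(2,4,6-triisopropylphenyl)-1,1'-binaphthyl-2,2'-diyl hydrogen phosphate (5 mol%), toluene, –30 °C; aqueous work-up
Reagents that add atoms: none
Why: Chiral phosphoric acid-catalysed crotylboration of an aromatic aldehyde, in which the closed chair transition state turns the (Z)-geometry into the syn C1/C2 relationship and the (R)-acid, hydrogen-bonded to a boronate oxygen, should direct addition to the Re face, giving (1R,2S).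

**Step 2**
Reactants: 3 (1R,2S)-2-methyl-1-(3,4,5-trimethoxyphenyl)but-3-en-1-ol
Product: 4 tert-butyl(dimethyl){[(1R,2S)-2-methyl-1-(3,4,5-trimethoxyphenyl)but-3-en-1-yl]oxy}silane
Conditions: t-BuMe2SiOSO2CF3, 2,6-lutidine, CH2Cl2, –78 → 0 °C
Reagents that add atoms: tert-butyldimethylsilyl trifluoromethanesulfonate, CC(C)(C)[Si](C)(C)OS(=O)(=O)C(F)(F)F
Why: Silylation of a hindered secondary benzylic alcohol with the silyl triflate masks the hydroxyl through the basic C–C bond-forming steps and prevents premature oxa-Michael closure onto the monoenone 14.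

**Step 3**
Reactants: 4 tert-butyl(dimethyl){[(1R,2S)-2-methyl-1-(3,4,5-trimethoxyphenyl)but-3-en-1-yl]oxy}silane
Product: 5 (3S,4R)-4-{[tert-butyl(dimethyl)silyl]oxy}-3-methyl-4-(3,4,5-trimethoxyphenyl)butan-1-ol
Conditions: 9-BBN, THF, 0 °C → rt; then NaOH, H2O2, 0 °C
Reagents that add atoms: hydrogen peroxide, OO
Why: Anti-Markovnikov hydroboration–oxidation of the terminal alkene with a bulky borane creates no stereocentre and leaves the silyl ether and the arene untouched.

**Step 4**
Reactants: 5 (3S,4R)-4-{[tert-butyl(dimethyl)silyl]oxy}-3-methyl-4-(3,4,5-trimethoxyphenyl)butan-1-ol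
Product: 6 (3S,4R)-4-{[tert-butyl(dimethyl)silyl]oxy}-3-methyl-4-(3,4,5-trimethoxyphenyl)butanal
Conditions: Dess–Martin periodinane, NaHCO3, CH2Cl2, 0 °C → rt
Reagents that add atoms: none
Why: Dess–Martin oxidation of the primary alcohol under buffered conditions is safe here because both stereocentres are β and γ to the new carbonyl and cannot epimerize.

**Step 5**
Reactants: 6 (3S,4R)-4-{[tert-butyl(dimethyl)silyl]oxy}-3-methyl-4-(3,4,5-trimethoxyphenyl)butanal; 7 allyl bromide
Product: 10 (3S,4R)-4-{[tert-butyl(dimethyl)silyl]oxy}-3-methyl-2-(prop-2-en-1-yl)-4-(3,4,5-trimethoxyphenyl)butanal (C2 epimers), via N-cyclohexyl imine 8 (not isolated), via allylated imine 9 (not isolated)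
Conditions: c-C6H11NH2, MgSO4, Et2O, rt; LiN(i-Pr)2, THF, –78 → 0 °C; 7, –78 °C → rt; AcOH–NaOAc buffer (pH 4.5), rt
Reagents that add atoms: none
Why: Stork metalloenamine alkylation, in which the lithiated N-cyclohexyl imine is mono-allylated without aldehyde self-condensation and mild acidic hydrolysis returns the aldehyde; the new α-centre forms as an epimer mixture, which is immaterial.

**Step 6**
Reactants: 10 (3S,4R)-4-{[tert-butyl(dimethyl)silyl]oxy}-3-methyl-2-(prop-2-en-1-yl)-4-(3,4,5-trimethoxyphenyl)butanal (C2 epimers); 11 but-3-en-2-one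
Product: 14 4-[(1R,2S)-1-{[tert-butyl(dimethyl)silyl]oxy}-1-(3,4,5-trimethoxyphenyl)propan-2-yl]-4-(prop-2-en-1-yl)cyclohex-2-en-1-one (C4 epimers), via pyrrolidine enamine 12 (not isolated), via keto aldehyde 13 (not isolated)
Conditions: pyrrolidine, toluene, reflux (Dean–Stark); 11, 0 °C → reflux; AcOH–NaOAc–H2O, rt; then KOH, MeOH, rt
Reagents that add atoms: none
Why: Robinson annulation in its enamine variant, in which the enamine of the α,α-disubstituted aldehyde adds to the vinyl ketone to create the quaternary carbon and base-mediated aldol condensation of the 1,5-keto aldehyde closes ring B; the quaternary centre forms unselectively, which is harmless.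

**Step 7**
Reactants: 14 4-[(1R,2S)-1-{[tert-butyl(dimethyl)silyl]oxy}-1-(3,4,5-trimethoxyphenyl)propan-2-yl]-4-(prop-2-en-1-yl)cyclohex-2-en-1-one (C4 epimers)
Product: 16 4-[(1R,2S)-1-{[tert-butyl(dimethyl)silyl]oxy}-1-(3,4,5-trimethoxyphenyl)propan-2-yl]-4-(prop-2-en-1-yl)cyclohexa-2,5-dien-1-one, via trimethylsilyl dienol ether 15 (not isolated)
Conditions: LiN(i-Pr)2, Me3SiCl, THF, –78 °C; then Pd(OAc)2 (1.1 equiv), MeCN, rt
Reagents that add atoms: none
Why: Ito–Saegusa oxidation, in which deprotonation can occur only at C6 because C4 is quaternary, and palladation of the silyl dienol ether with β-hydride elimination gives the cross-conjugated dienone whose former stereocentre is now prochiral.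

**Step 8**
Reactants: 16 4-[(1R,2S)-1-{[tert-butyl(dimethyl)silyl]oxy}-1-(3,4,5-trimethoxyphenyl)propan-2-yl]-4-(prop-2-en-1-yl)cyclohexa-2,5-dien-1-one
Product: 17 4-[(1R,2S)-1-hydroxy-1-(3,4,5-trimethoxyphenyl)propan-2-yl]-4-(prop-2-en-1-yl)cyclohexa-2,5-dien-1-one
Conditions: HF·pyridine, pyridine, THF, 0 °C → rt
Reagents that add atoms: none
Why: Fluoride cleavage of the silyl ether without base lets the hydroxy dienone be isolated, and any adduct that forms prematurely enters the same equilibrium in step 9.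

**Step 9**
Reactants: 17 4-[(1R,2S)-1-hydroxy-1-(3,4,5-trimethoxyphenyl)propan-2-yl]-4-(prop-2-en-1-yl)cyclohexa-2,5-dien-1-one
Product: 18 (2R,3S,3aS,7aS)-3-methyl-3a-(prop-2-en-1-yl)-2-(3,4,5-trimethoxyphenyl)-2,3,3a,7a-tetrahydro-1-benzofuran-6(7H)-one
Conditions: 1,8-diazabicyclo[5.4.0]undec-7-ene (DBU, 0.5 equiv), MeCN, 25 → 45 °C, until the isomer composition no longer changes
Reagents that add atoms: none
Why: The base activates the C2 hydroxyl, the alkoxide adds to the β-carbon of one enone arm and the enolate is protonated at C7, forming O1–C7a; the closest known reaction type is the diastereoselective desymmetrization of 4,4-disubstituted cyclohexa-2,5-dienones by intramolecular oxa-Michael addition. Ring A closes 5-exo-trig, and the short tether allows only a cis ring fusion, so C7a follows C3a. C3a is set by which of the two diastereotopic arms is attacked: in 18 the C2 aryl and C3 methyl groups lie on the convex face together with the angular allyl group, whereas closure on the other arm would press both under the folded ring B. Because the addition is reversible under base (retro-oxa-Michael through the C6 enolate), both adducts interconvert via 17 and the outcome reflects this stability difference, not the rates of closure. The step needs only selection between the two arms, since both give the same constitution, and this is secured by the fixed (2R,3S) centres from step 1, which are not touched.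

**Step 10**
Reactants: 18 (2R,3S,3aS,7aS)-3-methyl-3a-(prop-2-en-1-yl)-2-(3,4,5-trimethoxyphenyl)-2,3,3a,7a-tetrahydro-1-benzofuran-6(7H)-one
Product: 20 (2R,3S,3aS)-3-methyl-3a-(prop-2-en-1-yl)-2-(3,4,5-trimethoxyphenyl)-3,3a-dihydro-1-benzofuran-6(2H)-one, via trimethylsilyl dienol ether 19 (not isolated)
Conditions: Me3SiCl then LiN(i-Pr)2 (internal quench), THF, –78 °C; then Pd(OAc)2 (1.1 equiv), MeCN, rt
Reagents that add atoms: none
Why: Ito–Saegusa oxidation, in which the internal quench traps the C7 enolate before it can expel the C7a alkoxide and β-hydride elimination toward C7a gives the vinylogous ester, as in the dehydrogenation of tetrahydropyran-4-ones to dihydropyranones; C7a becomes sp2 while C2, C3 and C3a are untouched.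

**Step 11**
Reactants: 20 (2R,3S,3aS)-3-methyl-3a-(prop-2-en-1-yl)-2-(3,4,5-trimethoxyphenyl)-3,3a-dihydro-1-benzofuran-6(2H)-one
Product: 21 (2R,3S,3aR,4S,5S)-4,5-epoxy-3-methyl-3a-(prop-2-en-1-yl)-2-(3,4,5-trimethoxyphenyl)-3,3a,4,5-tetrahydro-1-benzofuran-6(2H)-one (oxirane anti to allyl)
Conditions: t-BuOOH, DBU, CH2Cl2, 0 °C → rt
Reagents that add atoms: tert-butyl hydroperoxide, CC(C)(C)OO
Why: Nucleophilic (Weitz–Scheffer-type) epoxidation in which the peroxide anion adds only to C4 of the simple enone arm, because the C7=C7a arm is a deactivated, fully substituted vinylogous ester and the allyl alkene is inert to a nucleophilic oxidant; the oxirane configuration is lost in step 12.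

**Step 12**
Reactants: 21 (2R,3S,3aR,4S,5S)-4,5-epoxy-3-methyl-3a-(prop-2-en-1-yl)-2-(3,4,5-trimethoxyphenyl)-3,3a,4,5-tetrahydro-1-benzofuran-6(2H)-one
Product: 22 (2R,3S,3aR)-5-methoxy-3-methyl-3a-(prop-2-en-1-yl)-2-(3,4,5-trimethoxyphenyl)-3,3a-dihydro-1-benzofuran-6(2H)-one
Conditions: NaOMe, MeOH, rt → 50 °C
Reagents that add atoms: methanol, CO
Why: Base-mediated methanolysis of an α,β-epoxy ketone to a 2-methoxy enone, in which methoxide opens the oxirane at C5 (α to the carbonyl, whereas C4 is neopentyl) and the β-hydroxy ketone dehydrates by E1cB, as in the classical preparation of diosphenol ethers.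

**Step 13**
Reactants: 22 (2R,3S,3aR)-5-methoxy-3-methyl-3a-(prop-2-en-1-yl)-2-(3,4,5-trimethoxyphenyl)-3,3a-dihydro-1-benzofuran-6(2H)-one
Product: 24 (2R,3S,3aS,5R)-5-methoxy-3-methyl-3a-(prop-2-en-1-yl)-2-(3,4,5-trimethoxyphenyl)-3,3a,4,5-tetrahydro-1-benzofuran-6(2H)-one, via lithium enolate 23 (not isolated)
Conditions: LiBH(s-Bu)3, THF, –78 °C; then 2,6-di-tert-butyl-4-methylphenol, –78 °C; cold pH 7 buffer
Reagents that add atoms: none
Why: Conjugate reduction with a trialkylborohydride followed by kinetic enolate protonation, in which hydride adds to the unsubstituted β-carbon C4 (the pattern of 1,4-reduction of steroidal 1-en-3-ones next to a quaternary carbon), the β-alkoxy arm and the allyl group are inert, and the bulky phenol should protonate C5 from the face opposite the angular allyl group, leaving methoxy syn to allyl (5R).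

**Compound list**
1 | 3,4,5-trimethoxybenzaldehyde | COc1cc(C=O)cc(OC)c1OC | starting material
2 | (Z)-crotylboronic acid pinacol ester, 4,4,5,5-tetramethyl-2-[(2Z)-but-2-en-1-yl]-1,3,2-dioxaborolane | C/C=C\CB1OC(C)(C)C(C)(C)O1 | starting material
3 | (1R,2S)-2-methyl-1-(3,4,5-trimethoxyphenyl)but-3-en-1-ol | C=C[C@H](C)[C@@H](O)c1cc(OC)c(OC)c(OC)c1 | intermediate
4 | tert-butyl(dimethyl){[(1R,2S)-2-methyl-1-(3,4,5-trimethoxyphenyl)but-3-en-1-yl]oxy}silane | C=C[C@H](C)[C@@H](O[Si](C)(C)C(C)(C)C)c1cc(OC)c(OC)c(OC)c1 | intermediate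
5 | (3S,4R)-4-{[tert-butyl(dimethyl)silyl]oxy}-3-methyl-4-(3,4,5-trimethoxyphenyl)butan-1-ol | OCC[C@H](C)[C@@H](O[Si](C)(C)C(C)(C)C)c1cc(OC)c(OC)c(OC)c1 | intermediate
6 | (3S,4R)-4-{[tert-butyl(dimethyl)silyl]oxy}-3-methyl-4-(3,4,5-trimethoxyphenyl)butanal | O=CC[C@H](C)[C@@H](O[Si](C)(C)C(C)(C)C)c1cc(OC)c(OC)c(OC)c1 | intermediate
7 | allyl bromide (3-bromoprop-1-ene) | C=CCBr | starting material
8 | (E)-N-cyclohexyl imine of 6 | C1CCCCC1/N=C/C[C@H](C)[C@@H](O[Si](C)(C)C(C)(C)C)c1cc(OC)c(OC)c(OC)c1 | intermediate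
9 | (E)-N-cyclohexyl imine of 10 (C2 epimers) | C1CCCCC1/N=C/C(CC=C)[C@H](C)[C@@H](O[Si](C)(C)C(C)(C)C)c1cc(OC)c(OC)c(OC)c1 | intermediate
10 | (3S,4R)-4-{[tert-butyl(dimethyl)silyl]oxy}-3-methyl-2-(prop-2-en-1-yl)-4-(3,4,5-trimethoxyphenyl)butanal (C2 epimers) | C=CCC(C=O)[C@H](C)[C@@H](O[Si](C)(C)C(C)(C)C)c1cc(OC)c(OC)c(OC)c1 | intermediate
11 | but-3-en-2-one (methyl vinyl ketone) | CC(=O)C=C | starting material
12 | 1-[(3S,4R)-4-{[tert-butyl(dimethyl)silyl]oxy}-3-methyl-2-(prop-2-en-1-yl)-4-(3,4,5-trimethoxyphenyl)but-1-en-1-yl]pyrrolidine (E/Z mixture) | C=CCC(=CN1CCCC1)[C@H](C)[C@@H](O[Si](C)(C)C(C)(C)C)c1cc(OC)c(OC)c(OC)c1 | intermediate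
13 | 2-[(1R,2S)-1-{[tert-butyl(dimethyl)silyl]oxy}-1-(3,4,5-trimethoxyphenyl)propan-2-yl]-5-oxo-2-(prop-2-en-1-yl)hexanal (C2 epimers) | C=CCC(C=O)(CCC(C)=O)[C@H](C)[C@@H](O[Si](C)(C)C(C)(C)C)c1cc(OC)c(OC)c(OC)c1 | intermediate
14 | 4-[(1R,2S)-1-{[tert-butyl(dimethyl)silyl]oxy}-1-(3,4,5-trimethoxyphenyl)propan-2-yl]-4-(prop-2-en-1-yl)cyclohex-2-en-1-one (C4 epimers) | C=CCC1([C@H](C)[C@@H](O[Si](C)(C)C(C)(C)C)c2cc(OC)c(OC)c(OC)c2)C=CC(=O)CC1 | intermediate
15 | trimethylsilyl dienol ether of 14 (1-trimethylsilyloxycyclohexa-1,5-diene, C4 epimers) | C=CCC1([C@H](C)[C@@H](O[Si](C)(C)C(C)(C)C)c2cc(OC)c(OC)c(OC)c2)C=CC(O[Si](C)(C)C)=CC1 | intermediate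
16 | 4-[(1R,2S)-1-{[tert-butyl(dimethyl)silyl]oxy}-1-(3,4,5-trimethoxyphenyl)propan-2-yl]-4-(prop-2-en-1-yl)cyclohexa-2,5-dien-1-one | C=CCC1([C@H](C)[C@@H](O[Si](C)(C)C(C)(C)C)c2cc(OC)c(OC)c(OC)c2)C=CC(=O)C=C1 | intermediate
17 | 4-[(1R,2S)-1-hydroxy-1-(3,4,5-trimethoxyphenyl)propan-2-yl]-4-(prop-2-en-1-yl)cyclohexa-2,5-dien-1-one | C=CCC1([C@H](C)[C@@H](O)c2cc(OC)c(OC)c(OC)c2)C=CC(=O)C=C1 | intermediate
18 | (2R,3S,3aS,7aS)-3-methyl-3a-(prop-2-en-1-yl)-2-(3,4,5-trimethoxyphenyl)-2,3,3a,7a-tetrahydro-1-benzofuran-6(7H)-one | C=CC[C@@]12C=CC(=O)C[C@@H]1O[C@@H](c1cc(OC)c(OC)c(OC)c1)[C@H]2C | intermediate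
19 | trimethylsilyl dienol ether of 18, (2R,3S,3aS,7aS)-6-trimethylsilyloxy-2,3,3a,7a-tetrahydro-1-benzofuran | C=CC[C@@]12C=CC(O[Si](C)(C)C)=C[C@@H]1O[C@@H](c1cc(OC)c(OC)c(OC)c1)[C@H]2C | intermediate
20 | (2R,3S,3aS)-3-methyl-3a-(prop-2-en-1-yl)-2-(3,4,5-trimethoxyphenyl)-3,3a-dihydro-1-benzofuran-6(2H)-one | C=CC[C@@]12C=CC(=O)C=C1O[C@@H](c1cc(OC)c(OC)c(OC)c1)[C@H]2C | intermediate
21 | (2R,3S,3aR,4S,5S)-4,5-epoxy-3-methyl-3a-(prop-2-en-1-yl)-2-(3,4,5-trimethoxyphenyl)-3,3a,4,5-tetrahydro-1-benzofuran-6(2H)-one | C=CC[C@@]12[C@@H]3O[C@@H]3C(=O)C=C1O[C@@H](c1cc(OC)c(OC)c(OC)c1)[C@H]2C | intermediate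
22 | (2R,3S,3aR)-5-methoxy-3-methyl-3a-(prop-2-en-1-yl)-2-(3,4,5-trimethoxyphenyl)-3,3a-dihydro-1-benzofuran-6(2H)-one | C=CC[C@@]12C=C(OC)C(=O)C=C1O[C@@H](c1cc(OC)c(OC)c(OC)c1)[C@H]2C | intermediate
23 | lithium (2R,3S,3aS)-5-methoxy-3-methyl-3a-(prop-2-en-1-yl)-2-(3,4,5-trimethoxyphenyl)-2,3,3a,4-tetrahydro-1-benzofuran-6-olate | C=CC[C@@]12CC(OC)=C([O-])C=C1O[C@@H](c1cc(OC)c(OC)c(OC)c1)[C@H]2C.[Li+] | intermediate
24 | (2R,3S,3aS,5R)-5-methoxy-3-methyl-3a-(prop-2-en-1-yl)-2-(3,4,5-trimethoxyphenyl)-3,3a,4,5-tetrahydro-1-benzofuran-6(2H)-one | C=CC[C@@]12C[C@@H](OC)C(=O)C=C1O[C@@H](c1cc(OC)c(OC)c(OC)c1)[C@H]2C | target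

**Totals**
Total step count: 13. Longest linear sequence: 13 steps (1 to 24).

**Steps most likely to fail**

Step 6. The Michael addition that creates the quaternary carbon may stall, because the enamine carbon is flanked by a branched, silyloxy-bearing chain; the vinyl ketone would then polymerize and the enamine hydrolyse back. The fallback sets out from aldehyde 6 and comes back at dienone 16. It makes the quaternary carbon by dearomatization instead of by a congested Michael addition. Diethylamine-catalysed Michael addition of 6, whose α-carbon is unbranched, to 11 should give the keto aldehyde F1. Aldol condensation (KOH, MeOH) closes the 4-monosubstituted cyclohexenone F2. Dehydrogenation with 2-iodoxybenzoic acid (DMSO, 70 °C) and tautomerization give the phenol F3. Oxidative Hosomi–Sakurai para-allylation of F3 (PhI(OAc)2, allyltrimethylsilane, (CF3)2CHOH, 0 °C) then installs allyl at the substituted para carbon and gives 16.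

Step 13. The proton may be delivered to the allyl-bearing face of the enolate, or the C5 configuration may be lost by enolization during work-up. The fallback sets out from dienone 20 and comes back at target 24. It introduces the C5 oxygen on the enolate instead of the C5 hydrogen. Conjugate reduction of 20 with LiBH(s-Bu)3 gives the lithium enolate F4. This is oxidized in the same flask with 2-(phenylsulfonyl)-3-phenyloxaziridine to the 5-hydroxy ketone F5. The oxidant should enter on the face the proton preferred, so a facial preference that spoils step 13 now places oxygen syn to allyl. O-Methylation under neutral conditions (MeI, Ag2O) gives 24.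

Step 9. The equilibrium may discriminate too little between the two enone arms, or the retro-addition may be too slow for the mixture to equilibrate. The fallback sets out from 17 and comes back at 18. It replaces thermodynamic substrate control by kinetic catalyst control. The closure is run without base at low temperature with a chiral phosphoric acid (the antipode of 3,3'-bis(2,4,6-triisopropylphenyl)-1,1'-binaphthyl-2,2'-diyl hydrogen phosphate that is matched with the C2/C3 centres). This is a known mode of enantioselective oxa-Michael desymmetrization of cyclohexadienones. No compound outside the list arises (F0).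

**Further compounds**
F1 | step 6 | 2-[(1R,2S)-1-{[tert-butyl(dimethyl)silyl]oxy}-1-(3,4,5-trimethoxyphenyl)propan-2-yl]-5-oxohexanal (C2 epimers) | CC(=O)CCC(C=O)[C@H](C)[C@@H](O[Si](C)(C)C(C)(C)C)c1cc(OC)c(OC)c(OC)c1
F2 | step 6 | 4-[(1R,2S)-1-{[tert-butyl(dimethyl)silyl]oxy}-1-(3,4,5-trimethoxyphenyl)propan-2-yl]cyclohex-2-en-1-one (C4 epimers) | O=C1C=CC(CC1)[C@H](C)[C@@H](O[Si](C)(C)C(C)(C)C)c1cc(OC)c(OC)c(OC)c1
F3 | step 6 | 4-[(1R,2S)-1-{[tert-butyl(dimethyl)silyl]oxy}-1-(3,4,5-trimethoxyphenyl)propan-2-yl]phenol | Oc1ccc(cc1)[C@H](C)[C@@H](O[Si](C)(C)C(C)(C)C)c1cc(OC)c(OC)c(OC)c1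
F0 | step 9 | none | none
F4 | step 13 | lithium (2R,3S,3aS)-3-methyl-3a-(prop-2-en-1-yl)-2-(3,4,5-trimethoxyphenyl)-2,3,3a,4-tetrahydro-1-benzofuran-6-olate | C=CC[C@@]12CC=C([O-])C=C1O[C@@H](c1cc(OC)c(OC)c(OC)c1)[C@H]2C.[Li+]
F5 | step 13 | (2R,3S,3aS,5R)-5-hydroxy-3-methyl-3a-(prop-2-en-1-yl)-2-(3,4,5-trimethoxyphenyl)-3,3a,4,5-tetrahydro-1-benzofuran-6(2H)-one | C=CC[C@@]12C[C@@H](O)C(=O)C=C1O[C@@H](c1cc(OC)c(OC)c(OC)c1)[C@H]2C
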